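## Retrosynthetic overview

- The target comes from one global hydride reduction of a benzodioxane that carries the side chain as an ethyl acrylate and the syringyl phenol as a pivalate.
- That benzodioxane is cut at both aryl C–O bonds of the dioxane (O-3–C-7 and O-4–C-8), giving an unprotected catechol acrylate and an enantiopure trans-3-aryl-2-(chloromethyl)oxirane. The two are joined in one flask with two ring closures, each stereocentre being inverted once.
- The epoxy chloride comes from Appel chlorination of a Sharpless epoxy alcohol, made from 4-O-pivaloylsinapyl alcohol, made from sinapic acid.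
- The catechol acrylate comes from a Wittig reaction on 3,4-dihydroxy-5-methoxybenzaldehyde.
- Ring order: oxirane (Sharpless), then a relay terminal oxirane and the 1,4-dioxane in the same operation. Both benzene rings are bought.

Assumption: intermediates present in the flask as sodium salts are listed in their neutral form. C-7/C-8/C-9 denote the aryl-bearing carbon, the CH2OH-bearing carbon and the CH2OH carbon; O-3/O-4 denote the ring A oxygens meta/para to the side chain.

## Route

Step 1
Reactants: 1 sinapic acid, (E)-3-(4-hydroxy-3,5-dimethoxyphenyl)prop-2-enoic acid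
Product: 3 4-[(E)-3-hydroxyprop-1-enyl]-2,6-dimethoxyphenyl 2,2-dimethylpropanoate, via mixed pivalic anhydride 2 (not isolated)
Conditions: PivCl (2.3 equiv), Et3N (2.6 equiv), DMAP (5 mol%), THF, 0 °C to rt; then NaBH4 (3 equiv), H2O, 0 °C
Reagents that add atoms: pivaloyl chloride, CC(C)(C)C(=O)Cl
Why: One acid chloride pivaloylates the phenol and activates the acid as mixed anhydride 2, whose unhindered cinnamoyl carbonyl is reduced 1,2 by borohydride (mixed-anhydride/NaBH4 reduction), while the doubly ortho-flanked aryl pivalate and the E-alkene are untouched; no stereocentre is formed.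

Step 2
Reactants: 3 4-[(E)-3-hydroxyprop-1-enyl]-2,6-dimethoxyphenyl 2,2-dimethylpropanoate
Product: 4 4-[(2R,3R)-3-(hydroxymethyl)oxiran-2-yl]-2,6-dimethoxyphenyl 2,2-dimethylpropanoate
Conditions: Ti(OiPr)4 (10 mol%), D-(−)-diethyl tartrate (12 mol%), t-BuOOH (2 equiv, decane), 4 Å MS, CH2Cl2, −20 °C
Reagents that add atoms: tert-butyl hydroperoxide, CC(C)(C)OO
Why: Sharpless asymmetric epoxidation of an E-cinnamyl-type alcohol, in which the D-(−)-tartrate/titanium catalyst delivers oxygen to the face that gives the (2R,3R)-epoxy alcohol, so both stereocentres of the route are created here; the acyloxy group keeps the benzylic epoxide from ionising.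

Step 3
Reactants: 4 4-[(2R,3R)-3-(hydroxymethyl)oxiran-2-yl]-2,6-dimethoxyphenyl 2,2-dimethylpropanoate
Product: 5 4-[(2R,3S)-3-(chloromethyl)oxiran-2-yl]-2,6-dimethoxyphenyl 2,2-dimethylpropanoate
Conditions: PPh3 (1.3 equiv), CCl4, NaHCO3, 70 °C
Reagents that add atoms: carbon tetrachloride, ClC(Cl)(Cl)Cl
Why: Appel reaction, in which chloride displaces the alkoxyphosphonium at the primary carbon only, so both epoxide stereocentres keep their spatial arrangement (the descriptor at the CH2Cl-bearing carbon changes from R to S by priority only).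

Step 4
Reactants: 6 3,4-dihydroxy-5-methoxybenzaldehyde
Product: 7 ethyl (E)-3-(3,4-dihydroxy-5-methoxyphenyl)prop-2-enoate
Conditions: Ph3P=CHCO2Et (1.2 equiv), toluene, 90 °C
Reagents that add atoms: ethyl (triphenylphosphoranylidene)acetate, CCOC(=O)C=P(c1ccccc1)(c1ccccc1)c1ccccc1
Why: Wittig olefination with a stabilised ylide, which tolerates free phenols and gives the E-acrylate; no stereocentre is formed.

Step 5
Reactants: 5 4-[(2R,3S)-3-(chloromethyl)oxiran-2-yl]-2,6-dimethoxyphenyl 2,2-dimethylpropanoate; 7 ethyl (E)-3-(3,4-dihydroxy-5-methoxyphenyl)prop-2-enoate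
Product: 10 ethyl (E)-3-[(2S,3S)-3-[3,5-dimethoxy-4-(2,2-dimethylpropanoyloxy)phenyl]-2-(hydroxymethyl)-8-methoxy-2,3-dihydro-1,4-benzodioxin-6-yl]prop-2-enoate, via chlorohydrin 8 (not isolated), via terminal oxirane 9 (not isolated)
Conditions: NaH (2.05 equiv), DMSO, 20 °C, Ar; then 5 (1.0 equiv), 20 to 45 °C; H2O quench at 0 °C
Reagents that add atoms: none
Why: Proposed new method: the disodium catecholate of 7 reacts first through its more basic and less hindered O-3 (O-4 is para-conjugated to the acrylate and flanked on both sides, as in the 3-O-selective alkylation of dianions of 4-acylcatechols) at the benzylic epoxide carbon C-7 of 5 by SN2 with inversion, the primary C–Cl bond being a much poorer electrophile for an aryloxide; the freed C-8 alkoxide then closes a terminal oxirane on C-9 (3-exo-tet, C-8 untouched) and the O-4 phenoxide opens it at C-8 in a 6-exo-tet SN2 with inversion, so each stereocentre of 5 is inverted exactly once and the trans-(2S,3S) dioxane results; the closest known reaction types are the catechol/epichlorohydrin annulation to 2-(hydroxymethyl)-1,4-benzodioxanes and the benzylic opening of trans-3-arylglycidol derivatives by aryloxides.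

Step 6
Reactants: 10 ethyl (E)-3-[(2S,3S)-3-[3,5-dimethoxy-4-(2,2-dimethylpropanoyloxy)phenyl]-2-(hydroxymethyl)-8-methoxy-2,3-dihydro-1,4-benzodioxin-6-yl]prop-2-enoate
Product: 11 4-[(2S,3S)-3-(hydroxymethyl)-7-[(E)-3-hydroxyprop-1-enyl]-5-methoxy-2,3-dihydro-1,4-benzodioxin-2-yl]-2,6-dimethoxyphenol
Conditions: i-Bu2AlH (7 equiv), CH2Cl2, −78 to 0 °C; aq. potassium sodium tartrate (KNaC4H4O6) work-up
Reagents that add atoms: none
Why: Hydride reduction with i-Bu2AlH converts the α,β-unsaturated ester 1,2 to the E-allylic alcohol and cleaves the aryl pivalate reductively in the same pot; the two ether stereocentres and the alkene geometry are not touched.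

## Compound list

1 | sinapic acid, (E)-3-(4-hydroxy-3,5-dimethoxyphenyl)prop-2-enoic acid | COc1cc(/C=C/C(=O)O)cc(OC)c1O | starting material
2 | (E)-3-[3,5-dimethoxy-4-(2,2-dimethylpropanoyloxy)phenyl]prop-2-enoic 2,2-dimethylpropanoic anhydride | COc1cc(/C=C/C(=O)OC(=O)C(C)(C)C)cc(OC)c1OC(=O)C(C)(C)C | intermediate (not isolated)
3 | 4-[(E)-3-hydroxyprop-1-enyl]-2,6-dimethoxyphenyl 2,2-dimethylpropanoate | COc1cc(/C=C/CO)cc(OC)c1OC(=O)C(C)(C)C | intermediate
4 | 4-[(2R,3R)-3-(hydroxymethyl)oxiran-2-yl]-2,6-dimethoxyphenyl 2,2-dimethylpropanoate (trans) | OC[C@H]1O[C@@H]1c1cc(OC)c(OC(=O)C(C)(C)C)c(OC)c1 | intermediate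
5 | 4-[(2R,3S)-3-(chloromethyl)oxiran-2-yl]-2,6-dimethoxyphenyl 2,2-dimethylpropanoate (trans) | ClC[C@H]1O[C@@H]1c1cc(OC)c(OC(=O)C(C)(C)C)c(OC)c1 | intermediate
6 | 3,4-dihydroxy-5-methoxybenzaldehyde | COc1cc(C=O)cc(O)c1O | starting material
7 | ethyl (E)-3-(3,4-dihydroxy-5-methoxyphenyl)prop-2-enoate | CCOC(=O)/C=C/c1cc(O)c(O)c(OC)c1 | intermediate
8 | ethyl (E)-3-[3-[(1S,2S)-3-chloro-1-[3,5-dimethoxy-4-(2,2-dimethylpropanoyloxy)phenyl]-2-hydroxypropoxy]-4-hydroxy-5-methoxyphenyl]prop-2-enoate | ClC[C@@H](O)[C@@H](Oc1cc(/C=C/C(=O)OCC)cc(OC)c1O)c1cc(OC)c(OC(=O)C(C)(C)C)c(OC)c1 | intermediate (not isolated)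
9 | ethyl (E)-3-[3-[(S)-[3,5-dimethoxy-4-(2,2-dimethylpropanoyloxy)phenyl][(2R)-oxiran-2-yl]methoxy]-4-hydroxy-5-methoxyphenyl]prop-2-enoate | C1O[C@H]1[C@@H](Oc1cc(/C=C/C(=O)OCC)cc(OC)c1O)c1cc(OC)c(OC(=O)C(C)(C)C)c(OC)c1 | intermediate (not isolated)
10 | ethyl (E)-3-[(2S,3S)-3-[3,5-dimethoxy-4-(2,2-dimethylpropanoyloxy)phenyl]-2-(hydroxymethyl)-8-methoxy-2,3-dihydro-1,4-benzodioxin-6-yl]prop-2-enoate (trans) | COc1cc([C@@H]2Oc3cc(/C=C/C(=O)OCC)cc(OC)c3O[C@H]2CO)cc(OC)c1OC(=O)C(C)(C)C | intermediate
11 | 4-[(2S,3S)-3-(hydroxymethyl)-7-[(E)-3-hydroxyprop-1-enyl]-5-methoxy-2,3-dihydro-1,4-benzodioxin-2-yl]-2,6-dimethoxyphenol | COc1cc([C@@H]2Oc3cc(/C=C/CO)cc(OC)c3O[C@H]2CO)cc(OC)c1O | target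

## Step count and risks

Total steps: 6. Longest linear sequence: 5 (1 → 3 → 4 → 5 → 10 → 11; step 4 is a one-step side branch).

**Most likely to fail, in order:**

**Step 5 (ring-forming cascade).** The risks are:
- the first attack may go to the CH2Cl carbon or come from O-4, giving the constitutional isomer;
- the last closure may go 7-endo instead of 6-exo;
- the product alkoxide may exchange with the ethyl ester, although such ester oligomers are all cleaved to 11 in step 6.

The fallback sets out from 7 (with 5) and comes back at 9, and so at 10. Compound 7 is mono-allylated at the more acidic O-4 (allyl bromide, K2CO3 1.0 equiv, DMF) to ethyl (E)-3-(3-hydroxy-5-methoxy-4-prop-2-enoxyphenyl)prop-2-enoate F1. Its sodium salt, now the only phenoxide, opens 5 at C-7, and the alkoxide closes to the isolable ethyl (E)-3-[3-[(S)-[3,5-dimethoxy-4-(2,2-dimethylpropanoyloxy)phenyl][(2R)-oxiran-2-yl]methoxy]-5-methoxy-4-prop-2-enoxyphenyl]prop-2-enoate F2. Pd(PPh3)4 with morpholine in THF removes the allyl group to give 9, which is cyclised separately with Cs2CO3 in DMF at 50 °C to 10. Regiochemistry is then fixed by a protecting group and each ring closure is run as its own operation.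

**Step 2 (Sharpless epoxidation).** The aryl-substituted epoxy alcohol may open or form in low ee under the titanium conditions. The fallback sets out from 3 and comes back at 5, bypassing 4. Compound 3 is converted (PPh3, CCl4) into 4-[(E)-3-chloroprop-1-enyl]-2,6-dimethoxyphenyl 2,2-dimethylpropanoate F3. This is epoxidised under Shi conditions (D-fructose-derived ketone catalyst, KHSO5, K2CO3 buffer, MeCN–dimethoxymethane–H2O, 0 °C). That catalyst gives the same facial sense as in the (R,R)-epoxide of trans-β-methylstyrene, which is the configuration of 5.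

**Step 1 (one-pot pivaloylation/reduction).** The phenol may be acylated by the mixed anhydride (oligomers), or some 1,4-reduction may occur. The fallback sets out from 1 and comes back at 3. Fischer esterification (MeOH, H2SO4) gives methyl (E)-3-(4-hydroxy-3,5-dimethoxyphenyl)prop-2-enoate F4. Reduction with i-Bu2AlH gives 4-[(E)-3-hydroxyprop-1-enyl]-2,6-dimethoxyphenol F5. Phenoxide-selective pivaloylation under biphasic conditions (PivCl, aq. NaOH, CH2Cl2, Bu4NHSO4, 0 °C) then gives 3.

## Further compounds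

F1 | step 5 | ethyl (E)-3-(3-hydroxy-5-methoxy-4-prop-2-enoxyphenyl)prop-2-enoate | CCOC(=O)/C=C/c1cc(O)c(OCC=C)c(OC)c1
F2 | step 5 | ethyl (E)-3-[3-[(S)-[3,5-dimethoxy-4-(2,2-dimethylpropanoyloxy)phenyl][(2R)-oxiran-2-yl]methoxy]-5-methoxy-4-prop-2-enoxyphenyl]prop-2-enoate | C1O[C@H]1[C@@H](Oc1cc(/C=C/C(=O)OCC)cc(OC)c1OCC=C)c1cc(OC)c(OC(=O)C(C)(C)C)c(OC)c1
F3 | step 2 | 4-[(E)-3-chloroprop-1-enyl]-2,6-dimethoxyphenyl 2,2-dimethylpropanoate | COc1cc(/C=C/CCl)cc(OC)c1OC(=O)C(C)(C)C
F4 | step 1 | methyl (E)-3-(4-hydroxy-3,5-dimethoxyphenyl)prop-2-enoate | COC(=O)/C=C/c1cc(OC)c(O)c(OC)c1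
F5 | step 1 | 4-[(E)-3-hydroxyprop-1-enyl]-2,6-dimethoxyphenol | COc1cc(/C=C/CO)cc(OC)c1O
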